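At 20.0 h, the last reading of the west run, J stands at 86.3% of the Q charged, after 87.1% at 10.0 h, and all four runs flatten near this height although Q rises from 1.1 M to 3 M.

the same everywhere: X 200 mM (held)
- north: Q 1.1 M; E 0.05 mol%; run made earlier
- south: Q 1.8 M; E 0.05 mol%; run made earlier
- south-west: Q 2.5 M; E 0.05 mol%; run made earlier
- west: Q 3 M; E 0.045 mol%; run made earlier
- gamma: Q 1.0 M; E 0.012 mol%; time 20 h
- theta: Q 3.0 M; E 0.015 mol%; time 20 h
- delta: Q 3.0 M; E 0.2 mol%; time 20 h
- alpha: Q 3.0 M; E 0.05 mol%; time 20 h

| north: time / h | north: J / % | south: time / h | south: J / % | south-west: time / h | south-west: J / % | west: time / h | west: J / % |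
|---|---|---|---|---|---|---|---|
| 2.00 | 33.4 | 1.50 | 38.2 | 1.50 | 45.3 | 1.50 | 43.0 |
| 5.00 | 63.7 | 3.00 | 59.4 | 3.00 | 69.5 | 3.00 | 67.4 |
| 10.0 | 81.9 | 6.00 | 79.5 | 6.00 | 84.8 | 6.00 | 83.3 |
| 15.0 | 86.2 | 10.0 | 87.3 | 10.0 | 86.6 | 10.0 | 87.1 |
| 20.0 | 88.6 | 20.0 | 88.9 | 20.0 | 87.3 | 20.0 | 86.3 |

(readings scatter by 1 percentage point)

- at the start none of X is in solution

1. all flasks from highest to lowest amount of J, in percent of the Q charged, at 20 h (gamma / theta / delta / alpha)
2. the same order at 2.0 h (gamma / theta / delta / alpha)
3. the amount of J, in percent of the Q charged of the flask you put first, at 20 h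
4. the amount of J, in percent of the Q charged of the flask you put last, at 20 h

The decision for the next run is whether 0.2 mol% of E buys more J than 0.05 mol%, or only speed. An equilibrium at held X would give speed alone, but a shortfall that stops growing late in the run and ignores the charge of Q also fits a loss of J to Q while Q lasts. If such a side step goes as [Q][J] and the making of J as [Q][E], their ratio goes as [J]/[E], so the charge of Q cancels and the loading ℓ of E on Q remains. The shortfall s of the plateau should then go as the inverse of ℓ, and the quantity to carry is the loss loading ℓs, the product s·ℓ, read here from the west run, which has the Q of delta: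

ℓs = 13.7% × 0.045 mol% = 0.0062 mol%

This is a reading, and it carries the scatter of 1 percentage point on the shortfall. Dividing by each loading gives:

J in alpha = 87.6%, J in delta = 96.9%

So the larger charge of E is worth making. If rates follow [E], the 20 h of gamma equal 4.36 h of the north run, which is less than the 5.00 h at which north read 63.7%, so gamma should end below that figure. This reckoning orders the flasks by [E] at both times, as the forecast does, but it parts from the forecast on the height of delta.

The forecast gives delta > alpha > theta > gamma at 20 h and delta > alpha > theta > gamma at 2.0 h, with 87% for the first flask and 57% for the last: “So the ceiling looks like an equilibrium at held X, not catalyst death.”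

The flasks give delta > alpha > theta > gamma and delta > alpha > theta > gamma, with delta at 93.8% and gamma at 50.3%.

    Q + E → L (k = 460 M⁻¹ h⁻¹)
    D + L → Z (k = 1.80 × 10⁵ M⁻¹ h⁻¹)
    Z → E + J (k = 2500 h⁻¹)
    Q + J → G (k = 0.0290 M⁻¹ h⁻¹)
    X ⇌ D, rate k5*(csat - [D]) (kL = 7.20 h⁻¹)

The shortfall of delta is the step Q + J → G: J ends at 93.8% with that step and at 100% in the same run without it, and G, with two Q in each, holds 6.15% of the Q charged, twice the 3.10% of ℓs/ℓ. In delta the forward step Q + E, taken at the charge, asks 8.28 M h⁻¹, more than the 1.44 M h⁻¹ of X crossing into a solution holding none. In the neighbouring flask, delta with Q at 1.2 M, the same step asks 1.32 M h⁻¹, less than that crossing, and G stands at 3.27% beside the 3.10% of ℓs/ℓ, with J at 96.7%.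

Readings and results are calculated with constants of no real substance; scatter was added.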